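**Retrosynthetic overview**
1. Target ⇐ global desilylation (step 18) ⇐ palladium-catalysed asymmetric C-3 prenylation of a 3-aryl-4-hydroxycoumarin (step 17), which sets the quaternary centre last, by catalyst control.
2. Cyclohexene ⇐ one-pot palladium-catalysed [4+2] carboannulation of alkenyl iodide/β-keto lactone 19 with styrene 20 (step 15). It forms the bond from the methyl-bearing alkene carbon to the ring CH2 and the bond from the aryl-bearing CH to the aroyl-bearing carbon. The temporary lactone is then opened, decarboxylated and ketonised under kinetic control to the all-cis ring (step 16).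
3. Enabling feature: in the cyclohexene the ring CH2 lies between the methyl-bearing sp2 carbon and a benzylic CH carrying an electron-rich 2,4-dioxygenated aryl group, and that CH is bonded to the CH alpha to the aryl ketone. The phenolic oxygen at C-5 of the chromane, ortho to C-6 which carries the ring, can hold this ketone α-carbon as a soft β-keto-lactone enolate four atoms away from an alkenyl iodide, so a styrene can supply the CH2–CH(aryl) unit.
4. 19 ⇐ symmetric acylphloroglucinol 9 + (2E,4Z)-5-iodohexa-2,4-dienal 5 by iminium-catalysed Friedel–Crafts alkylation/lactol formation (sets the benzylic centre), oxidation to the lactone, coumarin closure with the one remaining free phenol, and C-aroylation.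
5. Ring order: aromatic ring A (from phloroglucinol) → temporary dihydropyranone (steps 7–8) → coumarin pyranone (step 9) → cyclohexene (step 15) → temporary ring removed (step 16).

Key step: step 15

Assumption: TIPS = triisopropylsilyl, TIPSO = triisopropylsilyloxy; the target is the all-cis cyclohexene (ring carbons 1S,5R,6R; aryl, aroyl and aryl on one face) with a 3S quaternary centre; the facial sense of the catalyst in step 7 is taken from the accepted model, the enantiomer of the ligand in step 17 is chosen so that the 3S centre is formed, and both would be confirmed on model substrates.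

**Route**

Step 1
Reactants: 1 ethyl but-2-ynoate
Product: 2 ethyl (2Z)-3-iodobut-2-enoate
Conditions: NaI, AcOH, 115 °C
Reagents that add atoms: sodium iodide, [Na+].[I-]
Why: Conjugate hydroiodination of the ynoate (iodide adds to the β-carbon, the allenolate is protonated anti) should give the (Z)-β-iodo enoate with iodine cis to the ester.

Step 2
Reactants: 2 ethyl (2Z)-3-iodobut-2-enoate
Product: 3 (2Z)-3-iodobut-2-en-1-ol
Conditions: i-Bu2AlH (2.3 equiv), CH2Cl2, −78 to 0 °C; Rochelle salt work-up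
Reagents that add atoms: none
Why: Hydride reduction of the ester (DIBAL-H reduction) is a 1,2-process that should leave the alkenyl iodide and its geometry untouched.

Step 3
Reactants: 3 (2Z)-3-iodobut-2-en-1-ol
Product: 4 (2Z)-3-iodobut-2-enal
Conditions: MnO2 (activated, excess), CH2Cl2, rt, dark
Reagents that add atoms: none
Why: Allylic alcohol oxidation with manganese dioxide is neutral and heterogeneous, so the Z-iodoalkene should survive.

Step 4
Reactants: 4 (2Z)-3-iodobut-2-enal
Product: 5 (2E,4Z)-5-iodohexa-2,4-dienal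
Conditions: Ph3P=CHCHO (1.05 equiv), toluene, 60 °C, dark
Reagents that add atoms: (triphenylphosphoranylidene)acetaldehyde, O=CC=P(c1ccccc1)(c1ccccc1)c1ccccc1
Why: Wittig olefination with a stabilised ylide should give the new double bond as E and leave the Z-iodoalkene unchanged.

Step 5
Reactants: 6 phloroglucinol; 7 2,4-dihydroxyphenylacetic acid
Product: 8 2-(2,4-dihydroxyphenyl)-1-(2,4,6-trihydroxyphenyl)ethan-1-one
Conditions: BF3·OEt2, 85 °C; then aq. NaOAc
Reagents that add atoms: none
Why: BF3-mediated Friedel–Crafts acylation of a phenol by an arylacetic acid is the standard deoxybenzoin synthesis, and the threefold symmetry of phloroglucinol allows only one product.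

Step 6
Reactants: 8 2-(2,4-dihydroxyphenyl)-1-(2,4,6-trihydroxyphenyl)ethan-1-one
Product: 9 2-[2,4-bis(TIPSO)phenyl]-1-[2,6-dihydroxy-4-(TIPSO)phenyl]ethan-1-one
Conditions: TIPSCl (3.1 equiv), imidazole, DMF, 0 °C to rt
Reagents that add atoms: triisopropylsilyl chloride, CC(C)[Si](Cl)(C(C)C)C(C)C
Why: Selective silylation: the two hydroxyls flanking the ketone are hydrogen-bonded and hindered and should stay free with the bulky chloride, while the three other phenols are silylated; 9 keeps a mirror plane.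

Step 7
Reactants: 5 (2E,4Z)-5-iodohexa-2,4-dienal; 9 2-[2,4-bis(TIPSO)phenyl]-1-[2,6-dihydroxy-4-(TIPSO)phenyl]ethan-1-one
Product: 11 2-[2,4-bis(TIPSO)phenyl]-1-{(4R)-2,7-dihydroxy-4-[(1Z)-2-iodoprop-1-en-1-yl]-5-(TIPSO)-3,4-dihydro-2H-chromen-8-yl}ethan-1-one (lactol; both C-2 anomers), via hydroxy aldehyde 10 (not isolated)
Conditions: (R)-2-[diphenyl(trimethylsilyloxy)methyl]pyrrolidine (20 mol %), PhCO2H (20 mol %), 9 (1.3 equiv), toluene, −20 °C, dark
Reagents that add atoms: none
Why: Iminium-ion organocatalysis (Friedel–Crafts-type conjugate addition of an electron-rich phenol, then hemiacetalisation): the two nucleophilic ring carbons of 9 are equivalent, the C(Ph)2OSiMe3 group of the (R)-catalyst shields one face of the (E)-iminium so the arene should add to the other face of the β-carbon and set the benzylic centre as R, and the only neighbouring free hydroxyl closes the lactol.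

Step 8
Reactants: 11 lactol
Product: 12 (4R)-8-{2-[2,4-bis(TIPSO)phenyl]acetyl}-7-hydroxy-4-[(1Z)-2-iodoprop-1-en-1-yl]-5-(TIPSO)-3,4-dihydro-2H-chromen-2-one
Conditions: Dess–Martin periodinane (1.3 equiv), pyridine, CH2Cl2, 0 °C
Reagents that add atoms: none
Why: Dess–Martin oxidation of a lactol to the lactone is mild and should not touch the chelated phenol, the alkenyl iodide or the benzylic centre.

Step 9
Reactants: 12 dihydrocoumarin lactone
Product: 14 (4R)-9-[2,4-bis(TIPSO)phenyl]-10-hydroxy-4-[(1Z)-2-iodoprop-1-en-1-yl]-5-(TIPSO)-3,4-dihydro-2H,8H-pyrano[2,3-f]chromene-2,8-dione, via aryl imidazole-1-carboxylate 13 (not isolated)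
Conditions: CDI (1.5 equiv), THF, 40 °C; then DBU (2.2 equiv), 0 °C to rt; aq. citric acid work-up
Reagents that add atoms: 1,1'-carbonyldiimidazole, O=C(n1ccnc1)n1ccnc1
Why: Carbonylative cyclisation of a 2-hydroxydeoxybenzoin (O-acylation, then intramolecular Claisen-type C-acylation of the benzylic ketone enolate) should give the 3-aryl-4-hydroxycoumarin; its regiochemistry is fixed because the other ortho oxygen is tied up in the temporary lactone, and forming the reactive imidazolide before adding DBU is meant to outrun a Baker–Venkataraman-type attack on that lactone.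

Step 10
Reactants: 15 2,4-dihydroxybenzaldehyde
Product: 16 2,4-bis(TIPSO)benzaldehyde
Conditions: TIPSCl (2.3 equiv), imidazole, DMF, rt
Reagents that add atoms: triisopropylsilyl chloride, CC(C)[Si](Cl)(C(C)C)C(C)C
Why: Standard phenol silylation.

Step 11
Reactants: 16 2,4-bis(TIPSO)benzaldehyde
Product: 17 2,4-bis(TIPSO)benzoic acid
Conditions: NaClO2, NaH2PO4, 2-methylbut-2-ene, t-BuOH/H2O, 0 °C to rt
Reagents that add atoms: sodium chlorite, [Na+].[O-]Cl=O
Why: Pinnick oxidation converts the aldehyde to the acid under buffered conditions, and the alkene scavenger protects the electron-rich ring from hypochlorite.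

Step 12
Reactants: 17 2,4-bis(TIPSO)benzoic acid
Product: 18 1-[2,4-bis(TIPSO)benzoyl]-1H-imidazole
Conditions: CDI (1.1 equiv), THF, rt; used crude
Reagents that add atoms: 1,1'-carbonyldiimidazole, O=C(n1ccnc1)n1ccnc1
Why: Acyl imidazole formation with loss of CO2 gives a C-selective acylating agent.

Step 13
Reactants: 14 coumarin–lactone; 18 1-[2,4-bis(TIPSO)benzoyl]-1H-imidazole
Product: 19 (4R)-3-[2,4-bis(TIPSO)benzoyl]-9-[2,4-bis(TIPSO)phenyl]-10-hydroxy-4-[(1Z)-2-iodoprop-1-en-1-yl]-5-(TIPSO)-3,4-dihydro-2H,8H-pyrano[2,3-f]chromene-2,8-dione (C-3 epimers, partly enolised)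
Conditions: LiN(SiMe3)2 (3.2 equiv), THF, −78 °C; then 18 (1.2 equiv), −78 to −40 °C; AcOH quench
Reagents that add atoms: none
Why: Crossed Claisen C-acylation: the 4-hydroxycoumarin is masked as its unreactive lithium salt, the lactone enolate is acylated at carbon by the acyl imidazole, and the new C-3 centre is acidic and need not be controlled.

Step 14
Reactants: 16 2,4-bis(TIPSO)benzaldehyde
Product: 20 1-ethenyl-2,4-bis(TIPSO)benzene
Conditions: Ph3PCH3Br, KN(SiMe3)2, THF, 0 °C
Reagents that add atoms: methyltriphenylphosphonium bromide, C[P+](c1ccccc1)(c1ccccc1)c1ccccc1.[Br-]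
Why: Wittig methylenation of the aldehyde.

Step 15
Reactants: 19 alkenyl iodide β-keto lactone; 20 1-ethenyl-2,4-bis(TIPSO)benzene
Product: 21 cis-fused annulated lactone: the coumarin C-5 oxygen and C-6 are bridged by O–C(=O)–C(quaternary, R, bearing the 2,4-bis(TIPSO)benzoyl group) and the benzylic ring-fusion CH (R), and these two carbons are also part of the new 3-methylcyclohexene, whose CH next to the quaternary carbon (S) carries the 2,4-bis(TIPSO)phenyl group cis to the coumarin carbon
Conditions: Pd2(dba)3 (5 mol %), DPEphos (12 mol %), Ag2CO3 (2.5 equiv), 20 (3 equiv), 1,4-dioxane, 70 °C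
Reagents that add atoms: none
Why: Proposed new method: oxidative addition of zerovalent palladium into the C–I bond of the (Z)-alkenyl iodide and iodide abstraction by silver should give a cationic alkenylpalladium species that inserts styrene 20 with the alkenyl carbon going to the CH2 terminus, so that palladium ends at the benzylic carbon as an η3-benzyl complex stabilised by the electron-rich bis(silyloxy)arene; the tethered enolate of the β-keto lactone then attacks this benzylic carbon and closes the cyclohexene while zerovalent palladium is released. The closest known reaction types are the palladium-catalysed carboannulation of 1,3-dienes by alkenyl or aryl halides that carry a stabilised carbanion (Larock annulation, through η3-allyl palladium) and the palladium-catalysed benzylic alkylation of active methylene compounds (through η3-benzyl palladium); using a styrene as the two-carbon partner of such a [4+2] annulation is the untested part. The one ring that is closed, the carbocycle, is formed by intermolecular syn-carbopalladation followed by a 6-exo-tet displacement at the η3-benzyl carbon by the enolate carbon. The quaternary carbon is set by the tether (the new bond must form on the face of the lactone ring that carries the alkenyl arm, giving the cis-fused lactone; this centre is erased in step 16), and the benzylic centre is set relative to the centre from step 7 in a chair-like closure that keeps the aryl group equatorial and cis to the coumarin carbon, the two η3-benzyl epimers being expected to interconvert by palladium–palladium exchange. The step needs capture of the η3-benzyl intermediate to outrun β-hydride elimination to the Heck diene, which the cationic pathway, the bidentate ligand and the intramolecular soft nucleophile are meant to secure, and it needs insertion only at the styrene, which is secured because 19 has no other reactive alkene.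

Step 16
Reactants: 21 annulated lactone
Product: 24 3-[2,4-bis(TIPSO)phenyl]-6-{(1S,5R,6R)-6-[2,4-bis(TIPSO)benzoyl]-5-[2,4-bis(TIPSO)phenyl]-3-methylcyclohex-2-en-1-yl}-4,5-dihydroxy-7-(TIPSO)-2H-chromen-2-one, via β-keto acid 22 (not isolated), via enol 23 (not isolated)
Conditions: LiOH (3 equiv), THF/H2O, 0 °C; then AcOH to pH 5, 35 °C
Reagents that add atoms: none
Why: Saponification of the doubly activated aryl lactone (the 4-hydroxycoumarin is protected as its anion) and decarboxylation of the β-keto acid should give an exocyclic enol whose two flanking cis aryl groups are pushed pseudo-axial by allylic (A1,3) strain, so kinetic ketonisation delivers the proton to the open face anti to both and leaves the aroyl group cis to them, setting the all-cis ketone α-centre (R).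

Step 17
Reactants: 24 all-cis ketone 4-hydroxycoumarin
Product: 25 (3S)-3-[2,4-bis(TIPSO)phenyl]-6-{(1S,5R,6R)-6-[2,4-bis(TIPSO)benzoyl]-5-[2,4-bis(TIPSO)phenyl]-3-methylcyclohex-2-en-1-yl}-5-hydroxy-3-(3-methylbut-2-en-1-yl)-7-(TIPSO)chromane-2,4-dione
Conditions: prenyl acetate (1.5 equiv), Pd2(dba)3·CHCl3 (2.5 mol %), trans-N,N'-(cyclohexane-1,2-diyl)bis[2-(diphenylphosphino)benzamide] (7.5 mol %; the antipode that gives the (3S) product), Et3N (1.1 equiv), CH2Cl2, rt
Reagents that add atoms: 3-methylbut-2-en-1-yl acetate (prenyl acetate), CC(=O)OCC=C(C)C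
Why: Tsuji–Trost asymmetric allylic alkylation: the acidic 3-aryl-4-hydroxycoumarin should attack the η3-prenyl palladium complex at its unsubstituted terminus through C-3 (O-prenyl products re-ionise and funnel to the C-alkylated dione), and the chiral ligand pocket selects the enolate face so the quaternary centre forms as 3S independently of the remote ring centres, under conditions too weakly basic to epimerise the ketone α-carbon.

Step 18
Reactants: 25 heptakis-TIPS ether
Product: 26 (3S)-3-(2,4-dihydroxyphenyl)-6-[(1S,5R,6R)-6-(2,4-dihydroxybenzoyl)-5-(2,4-dihydroxyphenyl)-3-methylcyclohex-2-en-1-yl]-5,7-dihydroxy-3-(3-methylbut-2-en-1-yl)chromane-2,4-dione (target)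
Conditions: Bu4NF (8 equiv), AcOH (8 equiv), THF, 0 °C
Reagents that add atoms: none
Why: Fluoride-mediated desilylation of aryl silyl ethers, buffered with acetic acid so that the base-labile β-keto lactone, the prenyl group and the epimerisable all-cis ketone are not exposed to free phenoxide or to acid.

**Compound list**

1 | ethyl but-2-ynoate | CC#CC(=O)OCC | starting material
2 | ethyl (2Z)-3-iodobut-2-enoate | CCOC(=O)/C=C(/C)I | intermediate
3 | (2Z)-3-iodobut-2-en-1-ol | OC/C=C(/C)I | intermediate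
4 | (2Z)-3-iodobut-2-enal | O=C/C=C(/C)I | intermediate
5 | (2E,4Z)-5-iodohexa-2,4-dienal | O=C/C=C/C=C(/C)I | intermediate
6 | phloroglucinol (benzene-1,3,5-triol) | Oc1cc(O)cc(O)c1 | starting material
7 | 2,4-dihydroxyphenylacetic acid | OC(=O)Cc1ccc(O)cc1O | starting material
8 | 2-(2,4-dihydroxyphenyl)-1-(2,4,6-trihydroxyphenyl)ethan-1-one | O=C(Cc1ccc(O)cc1O)c1c(O)cc(O)cc1O | intermediate
9 | 2-[2,4-bis(TIPSO)phenyl]-1-[2,6-dihydroxy-4-(TIPSO)phenyl]ethan-1-one | O=C(Cc1ccc(O[Si](C(C)C)(C(C)C)C(C)C)cc1O[Si](C(C)C)(C(C)C)C(C)C)c1c(O)cc(O[Si](C(C)C)(C(C)C)C(C)C)cc1O | intermediate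
10 | (3R,4Z)-3-{3-[2-(2,4-bis(TIPSO)phenyl)acetyl]-2,4-dihydroxy-6-(TIPSO)phenyl}-5-iodohex-4-enal (not isolated) | O=CC[C@H](/C=C(/C)I)c1c(O)c(C(=O)Cc2ccc(O[Si](C(C)C)(C(C)C)C(C)C)cc2O[Si](C(C)C)(C(C)C)C(C)C)c(O)cc1O[Si](C(C)C)(C(C)C)C(C)C | intermediate
11 | 2-[2,4-bis(TIPSO)phenyl]-1-{(4R)-2,7-dihydroxy-4-[(1Z)-2-iodoprop-1-en-1-yl]-5-(TIPSO)-3,4-dihydro-2H-chromen-8-yl}ethan-1-one (lactol, both anomers) | O=C(Cc1ccc(O[Si](C(C)C)(C(C)C)C(C)C)cc1O[Si](C(C)C)(C(C)C)C(C)C)c1c(O)cc(O[Si](C(C)C)(C(C)C)C(C)C)c2c1OC(O)C[C@@H]2/C=C(/C)I | intermediate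
12 | (4R)-8-{2-[2,4-bis(TIPSO)phenyl]acetyl}-7-hydroxy-4-[(1Z)-2-iodoprop-1-en-1-yl]-5-(TIPSO)-3,4-dihydro-2H-chromen-2-one | O=C(Cc1ccc(O[Si](C(C)C)(C(C)C)C(C)C)cc1O[Si](C(C)C)(C(C)C)C(C)C)c1c(O)cc(O[Si](C(C)C)(C(C)C)C(C)C)c2c1OC(=O)C[C@@H]2/C=C(/C)I | intermediate
13 | (4R)-8-{2-[2,4-bis(TIPSO)phenyl]acetyl}-4-[(1Z)-2-iodoprop-1-en-1-yl]-2-oxo-5-(TIPSO)-3,4-dihydro-2H-chromen-7-yl 1H-imidazole-1-carboxylate (not isolated) | O=C(Cc1ccc(O[Si](C(C)C)(C(C)C)C(C)C)cc1O[Si](C(C)C)(C(C)C)C(C)C)c1c(OC(=O)n3ccnc3)cc(O[Si](C(C)C)(C(C)C)C(C)C)c2c1OC(=O)C[C@@H]2/C=C(/C)I | intermediate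
14 | (4R)-9-[2,4-bis(TIPSO)phenyl]-10-hydroxy-4-[(1Z)-2-iodoprop-1-en-1-yl]-5-(TIPSO)-3,4-dihydro-2H,8H-pyrano[2,3-f]chromene-2,8-dione | O=C1Oc2cc(O[Si](C(C)C)(C(C)C)C(C)C)c3c(OC(=O)C[C@@H]3/C=C(/C)I)c2C(O)=C1c1ccc(O[Si](C(C)C)(C(C)C)C(C)C)cc1O[Si](C(C)C)(C(C)C)C(C)C | intermediate
15 | 2,4-dihydroxybenzaldehyde | O=Cc1ccc(O)cc1O | starting material
16 | 2,4-bis(TIPSO)benzaldehyde | O=Cc1ccc(O[Si](C(C)C)(C(C)C)C(C)C)cc1O[Si](C(C)C)(C(C)C)C(C)C | intermediate
17 | 2,4-bis(TIPSO)benzoic acid | OC(=O)c1ccc(O[Si](C(C)C)(C(C)C)C(C)C)cc1O[Si](C(C)C)(C(C)C)C(C)C | intermediate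
18 | 1-[2,4-bis(TIPSO)benzoyl]-1H-imidazole | O=C(c1ccc(O[Si](C(C)C)(C(C)C)C(C)C)cc1O[Si](C(C)C)(C(C)C)C(C)C)n1ccnc1 | intermediate
19 | (4R)-3-[2,4-bis(TIPSO)benzoyl]-9-[2,4-bis(TIPSO)phenyl]-10-hydroxy-4-[(1Z)-2-iodoprop-1-en-1-yl]-5-(TIPSO)-3,4-dihydro-2H,8H-pyrano[2,3-f]chromene-2,8-dione (C-3 epimers) | O=C1Oc2cc(O[Si](C(C)C)(C(C)C)C(C)C)c3c(OC(=O)C(C(=O)c4ccc(O[Si](C(C)C)(C(C)C)C(C)C)cc4O[Si](C(C)C)(C(C)C)C(C)C)[C@@H]3/C=C(/C)I)c2C(O)=C1c1ccc(O[Si](C(C)C)(C(C)C)C(C)C)cc1O[Si](C(C)C)(C(C)C)C(C)C | intermediate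
20 | 1-ethenyl-2,4-bis(TIPSO)benzene | C=Cc1ccc(O[Si](C(C)C)(C(C)C)C(C)C)cc1O[Si](C(C)C)(C(C)C)C(C)C | intermediate
21 | cis-fused annulated β-keto lactone (quaternary aroyl-bearing carbon R, aryl-bearing CH S, ring-fusion benzylic CH R; 3-methylcyclohexene fused to the temporary lactone of 19) | O=C1Oc2cc(O[Si](C(C)C)(C(C)C)C(C)C)c3c(OC(=O)[C@]4(C(=O)c5ccc(O[Si](C(C)C)(C(C)C)C(C)C)cc5O[Si](C(C)C)(C(C)C)C(C)C)[C@H](c5ccc(O[Si](C(C)C)(C(C)C)C(C)C)cc5O[Si](C(C)C)(C(C)C)C(C)C)CC(C)=C[C@H]34)c2C(O)=C1c1ccc(O[Si](C(C)C)(C(C)C)C(C)C)cc1O[Si](C(C)C)(C(C)C)C(C)C | intermediate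
22 | (1R,2R,6S)-1-[2,4-bis(TIPSO)benzoyl]-6-[2,4-bis(TIPSO)phenyl]-2-{3-[2,4-bis(TIPSO)phenyl]-4,5-dihydroxy-2-oxo-7-(TIPSO)-2H-chromen-6-yl}-4-methylcyclohex-3-ene-1-carboxylic acid (not isolated) | O=C1Oc2cc(O[Si](C(C)C)(C(C)C)C(C)C)c([C@H]3C=C(C)C[C@@H](c4ccc(O[Si](C(C)C)(C(C)C)C(C)C)cc4O[Si](C(C)C)(C(C)C)C(C)C)[C@]3(C(O)=O)C(=O)c3ccc(O[Si](C(C)C)(C(C)C)C(C)C)cc3O[Si](C(C)C)(C(C)C)C(C)C)c(O)c2C(O)=C1c1ccc(O[Si](C(C)C)(C(C)C)C(C)C)cc1O[Si](C(C)C)(C(C)C)C(C)C | intermediate
23 | enol of 24 (exocyclic C=C(OH)aryl at the former quaternary carbon; the two other ring centres as in 22; not isolated) | O=C1Oc2cc(O[Si](C(C)C)(C(C)C)C(C)C)c([C@H]3C=C(C)C[C@@H](c4ccc(O[Si](C(C)C)(C(C)C)C(C)C)cc4O[Si](C(C)C)(C(C)C)C(C)C)C3=C(O)c3ccc(O[Si](C(C)C)(C(C)C)C(C)C)cc3O[Si](C(C)C)(C(C)C)C(C)C)c(O)c2C(O)=C1c1ccc(O[Si](C(C)C)(C(C)C)C(C)C)cc1O[Si](C(C)C)(C(C)C)C(C)C | intermediate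
24 | 3-[2,4-bis(TIPSO)phenyl]-6-{(1S,5R,6R)-6-[2,4-bis(TIPSO)benzoyl]-5-[2,4-bis(TIPSO)phenyl]-3-methylcyclohex-2-en-1-yl}-4,5-dihydroxy-7-(TIPSO)-2H-chromen-2-one | O=C1Oc2cc(O[Si](C(C)C)(C(C)C)C(C)C)c([C@H]3C=C(C)C[C@@H](c4ccc(O[Si](C(C)C)(C(C)C)C(C)C)cc4O[Si](C(C)C)(C(C)C)C(C)C)[C@H]3C(=O)c3ccc(O[Si](C(C)C)(C(C)C)C(C)C)cc3O[Si](C(C)C)(C(C)C)C(C)C)c(O)c2C(O)=C1c1ccc(O[Si](C(C)C)(C(C)C)C(C)C)cc1O[Si](C(C)C)(C(C)C)C(C)C | intermediate
25 | (3S)-3-[2,4-bis(TIPSO)phenyl]-6-{(1S,5R,6R)-6-[2,4-bis(TIPSO)benzoyl]-5-[2,4-bis(TIPSO)phenyl]-3-methylcyclohex-2-en-1-yl}-5-hydroxy-3-(3-methylbut-2-en-1-yl)-7-(TIPSO)chromane-2,4-dione | CC(C)=CC[C@@]1(c2ccc(O[Si](C(C)C)(C(C)C)C(C)C)cc2O[Si](C(C)C)(C(C)C)C(C)C)C(=O)Oc2cc(O[Si](C(C)C)(C(C)C)C(C)C)c([C@H]3C=C(C)C[C@@H](c4ccc(O[Si](C(C)C)(C(C)C)C(C)C)cc4O[Si](C(C)C)(C(C)C)C(C)C)[C@H]3C(=O)c3ccc(O[Si](C(C)C)(C(C)C)C(C)C)cc3O[Si](C(C)C)(C(C)C)C(C)C)c(O)c2C1=O | intermediate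
26 | (3S)-3-(2,4-dihydroxyphenyl)-6-[(1S,5R,6R)-6-(2,4-dihydroxybenzoyl)-5-(2,4-dihydroxyphenyl)-3-methylcyclohex-2-en-1-yl]-5,7-dihydroxy-3-(3-methylbut-2-en-1-yl)chromane-2,4-dione | CC(C)=CC[C@@]1(c2ccc(O)cc2O)C(=O)Oc2cc(O)c([C@H]3C=C(C)C[C@@H](c4ccc(O)cc4O)[C@H]3C(=O)c3ccc(O)cc3O)c(O)c2C1=O | target

**Step count and risks**

Total steps: 18. Longest linear sequence: 12 steps (1–4, 7–9, 13, 15–18).

Most likely to fail:

1. Step 15 (proposed new method). What may go wrong: β-hydride elimination from the benzylpalladium intermediate outruns ring closure and gives the open Heck diene, or the benzylic carbon is formed without facial control because the η3-benzyl epimers do not equilibrate. Fallback (sets out from 19 and 20, comes back at 21), using known reaction types in two operations: hydroboration of 20 with 9-BBN in THF would give the alkylborane 9-[2-(2,4-bis(TIPSO)phenyl)ethyl]-9-borabicyclo[3.3.1]nonane F1. B-alkyl Suzuki–Miyaura coupling of F1 with iodide 19 (Pd(dppf)Cl2, AsPh3, Cs2CO3, DMF/THF/H2O) would make the first ring bond with retention of alkene geometry and give the (Z)-alkene β-keto lactone F2. Oxidation of the electron-rich benzylic CH2 of F2 with DDQ (cross-dehydrogenative coupling) would then generate an oxygen-stabilised benzylic cation that the enol of the β-keto lactone captures in a chair-like six-membered closure with the aryl group equatorial, giving 21.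

2. Step 16. What may go wrong: loss of kinetic control in the ketonisation (proton delivered to the face syn to the aryl groups, or later epimerisation of the ketone α-carbon to the more stable all-trans ring), or retro-Claisen cleavage of the aroyl group by hydroxide. Fallback (sets out from 21, comes back at 24): transesterification of 21 with allyl alcohol and catalytic DMAP would open the lactone to the allyl β-keto ester prop-2-en-1-yl ester of acid 22 F3. Palladium-catalysed decarboxylative protonation of F3 (Pd(OAc)2, a chiral phosphinooxazoline ligand whose enantiomer is chosen to reinforce the substrate bias, HCO2H, 1,4-dioxane, 40 °C) would then protonate a palladium enolate under neutral, catalyst-controlled conditions to give 24.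

3. Step 7. What may go wrong: scrambling of the Z-iodoalkene geometry through reversible trienamine formation, competing 1,6-addition with displacement of iodide, or sluggish attack by the acyl-deactivated arene. Fallback (sets out from 5 and 9, comes back at 12 and so also replaces step 8): oxidative N-heterocyclic-carbene catalysis (chiral aminoindanol-derived triazolium salt, 3,3',5,5'-tetra-tert-butyldiphenoquinone, catalytic base, toluene) would convert 5 into a dienoyl azolium that the phenol 9 attacks at the β-carbon and then acylates on oxygen, giving lactone 12 directly without enamine intermediates; no compound outside the list is made (none F0).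

Further compounds
F1 | step 15 | 9-[2-(2,4-bis(TIPSO)phenyl)ethyl]-9-borabicyclo[3.3.1]nonane | C(Cc1ccc(O[Si](C(C)C)(C(C)C)C(C)C)cc1O[Si](C(C)C)(C(C)C)C(C)C)B1C2CCCC1CCC2
F2 | step 15 | analogue of 19 with a (1Z)-4-[2,4-bis(TIPSO)phenyl]-2-methylbut-1-en-1-yl group in place of the iodopropenyl group (same configuration at the benzylic carbon) | O=C1Oc2cc(O[Si](C(C)C)(C(C)C)C(C)C)c3c(OC(=O)C(C(=O)c4ccc(O[Si](C(C)C)(C(C)C)C(C)C)cc4O[Si](C(C)C)(C(C)C)C(C)C)[C@@H]3/C=C(/C)CCc3ccc(O[Si](C(C)C)(C(C)C)C(C)C)cc3O[Si](C(C)C)(C(C)C)C(C)C)c2C(O)=C1c1ccc(O[Si](C(C)C)(C(C)C)C(C)C)cc1O[Si](C(C)C)(C(C)C)C(C)C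
F3 | step 16 | prop-2-en-1-yl (1R,2R,6S)-1-[2,4-bis(TIPSO)benzoyl]-6-[2,4-bis(TIPSO)phenyl]-2-{3-[2,4-bis(TIPSO)phenyl]-4,5-dihydroxy-2-oxo-7-(TIPSO)-2H-chromen-6-yl}-4-methylcyclohex-3-ene-1-carboxylate | O=C1Oc2cc(O[Si](C(C)C)(C(C)C)C(C)C)c([C@H]3C=C(C)C[C@@H](c4ccc(O[Si](C(C)C)(C(C)C)C(C)C)cc4O[Si](C(C)C)(C(C)C)C(C)C)[C@]3(C(=O)OCC=C)C(=O)c3ccc(O[Si](C(C)C)(C(C)C)C(C)C)cc3O[Si](C(C)C)(C(C)C)C(C)C)c(O)c2C(O)=C1c1ccc(O[Si](C(C)C)(C(C)C)C(C)C)cc1O[Si](C(C)C)(C(C)C)C(C)C
F0 | step 7 | none | none
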